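## Retrosynthetic overview

- The target is cut at C12–C13: a B-alkyl Suzuki coupling joins a 6β-acetoxy-9α-hydroxy-9-vinyl decalin to a 4-bromo unsaturated lactam made from tetramic acid.
- The 9α-OH/C11 unit comes from a 9(11)-exo-methylene group, epoxidised from the α face and homologated by one carbon; the exo-methylene comes from a C9 ketone and the 6β-OAc from a C6 ketone.
- The trans-decalin-6,9-dione comes from one acid cascade on a 4-methoxy-4-methylcyclohexenone: a 1,2-methyl shift C9→C10 (quaternary centre plus C9 carbonyl), then cation–enol closure of ring A (C4–C5).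
- The cascade substrate comes from para-cresol (ring B and C20), dimethylzinc (C17, catalytic desymmetrisation fixes the absolute configuration) and homoprenyl bromide (C1–C4, C18, C19).
- Ring order: ring B (dearomatised arene), then ring A (cascade), then the lactam ring attached last.

Assumption: positions are cited by labdane numbering (decalin C1–C10, tether C11/C12, lactam C13–C16, C17 on C8, C18/C19 on C4, C20 on C10), and the antipode of the step 2 ligand is the one that gives the (4R) product.

## Route

Step 1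
Reactants: 1 4-methylphenol (para-cresol)
Product: 2 4-methoxy-4-methylcyclohexa-2,5-dien-1-one
Conditions: PhI(OAc)2 (1.1 equiv), MeOH, 0 °C to rt
Reagents that add atoms: methanol, CO
Why: Oxidative dearomatisation of a para-alkylphenol in methanol (capture of the phenoxenium ion at the para carbon) is a standard route to 4-alkoxy-4-alkylcyclohexadienones, and the product is prochiral so no stereocentre is set.

Step 2
Reactants: 2 4-methoxy-4-methylcyclohexa-2,5-dien-1-one
Product: 3 (4R,5R)-4-methoxy-4,5-dimethylcyclohex-2-en-1-one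
Conditions: Me2Zn (1.5 equiv), Cu(OTf)2 (2 mol %), (S)-BINOL-derived N,N-bis[(R)-1-phenylethyl]phosphoramidite (4 mol %), toluene, −25 °C; then 1 M HCl, 0 °C
Reagents that add atoms: dimethylzinc, C[Zn]C
Why: Copper/phosphoramidite-catalysed asymmetric conjugate addition desymmetrises the dienone by selecting one enantiotopic C=C, which fixes C4 as R (the later C9, whose methyl becomes C20), while the methyl enters syn to the small methoxy group to set C5 (the later C8, re-equilibrated in step 4, so its diastereomer ratio is not critical).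

Step 3
Reactants: 3 (4R,5R)-4-methoxy-4,5-dimethylcyclohex-2-en-1-one; 4 5-bromo-2-methylpent-2-ene
Product: 7 (4R,5R)-4-methoxy-4,5-dimethyl-3-(4-methylpent-3-en-1-yl)cyclohex-2-en-1-one, via Grignard reagent 5 (not isolated), via silyl enol ether 6 (not isolated)
Conditions: 4, Mg, THF, rt; then 3, CuBr·SMe2 (10 mol %), TMSCl (2 equiv), THF, −78 °C; crude 6, Pd(OAc)2 (10 mol %), O2 (1 atm), DMSO, rt
Reagents that add atoms: none
Why: Copper-catalysed Grignard 1,4-addition with TMSCl trapping gives the regiodefined silyl enol ether, and Saegusa–Ito dehydrogenation (aerobic Larock variant) restores the C2=C3 double bond, which erases the transient C3 stereocentre and gives the β-substituted enone needed for the shift.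

Step 4
Reactants: 7 (4R,5R)-4-methoxy-4,5-dimethyl-3-(4-methylpent-3-en-1-yl)cyclohex-2-en-1-one
Product: 9 (3R,4aS,8aS)-3,4a,8,8-tetramethyloctahydronaphthalene-1,4-dione, via monocyclic 1,4-dione 8 (not isolated)
Conditions: TfOH (3 equiv), H2O (2 equiv), (CF3)2CHOH/CH2Cl2 4:1, −20 °C to rt; then NaOMe (0.2 equiv), MeOH, rt
Reagents that add atoms: water, O
Why: Proposed new method: O-protonation of the enone makes C10 cationic and the pseudo-axial C9 methyl migrates suprafacially to it, pushed by the methoxy lone pair (vinylogous semipinacol, closest known type the quinol–enedione/dienone–phenol 1,2-shift), which converts the (R) carbinol centre into the (S) quaternary C10; hydrolysis of the oxocarbenium releases methanol, and the C5 enol is then alkylated by the tertiary cation from protonation of the prenyl-type alkene (closest known type an enol-terminated cation–olefin cyclisation) to close ring A, after which enolisation equilibrates C5 to the trans ring fusion and C8 to the equatorial α-methyl.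

Step 5
Reactants: 9 (3R,4aS,8aS)-3,4a,8,8-tetramethyloctahydronaphthalene-1,4-dione
Product: 10 (2R,4R,4aS,8aS)-4-hydroxy-2,5,5,8a-tetramethyloctahydronaphthalen-1(2H)-one
Conditions: LiBH(s-Bu)3 (1.05 equiv), THF, −78 °C; then H2O
Reagents that add atoms: none
Why: The bulky hydride reduces only the C6 ketone because the C9 carbonyl is flanked by the quaternary C10 and the methyl-bearing C8, and it must approach C6 from the α face because the β face is blocked by the 1,3-diaxial C4β and C10 methyls, which gives the axial 6β-alcohol (chemo- and diastereoselective ketone reduction).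

Step 6
Reactants: 10 (2R,4R,4aS,8aS)-4-hydroxy-2,5,5,8a-tetramethyloctahydronaphthalen-1(2H)-one
Product: 11 (1R,3R,4aS,8aS)-3,4a,8,8-tetramethyl-4-methylidenedecahydronaphthalen-1-ol
Conditions: Ph3PCH3Br (4 equiv), KOtBu (4 equiv), toluene, 90 °C
Reagents that add atoms: methyltriphenylphosphonium bromide, C[P+](c1ccccc1)(c1ccccc1)c1ccccc1.[Br-]
Why: Wittig methylenation with excess ylide and KOtBu in hot toluene is the established way to methylenate hindered α,α,α'-trisubstituted cyclohexanones, the C6 alkoxide is inert, and C8 stays at its thermodynamic equatorial configuration.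

Step 7
Reactants: 11 (1R,3R,4aS,8aS)-3,4a,8,8-tetramethyl-4-methylidenedecahydronaphthalen-1-ol
Product: 12 (1R,2R,4R,4aS,8aS)-2,5,5,8a-tetramethyloctahydro-2H-spiro[naphthalene-1,2'-oxiran]-4-ol
Conditions: mCPBA (1.3 equiv), NaHCO3, CH2Cl2, 0 °C
Reagents that add atoms: 3-chloroperoxybenzoic acid (mCPBA), OOC(=O)c1cccc(Cl)c1
Why: Prilezhaev epoxidation of the exocyclic alkene takes place on the α face, anti to the adjacent axial C10 methyl, so the new C9–O bond is α (axial) and C9 is set as R.

Step 8
Reactants: 12 (1R,2R,4R,4aS,8aS)-2,5,5,8a-tetramethyloctahydro-2H-spiro[naphthalene-1,2'-oxiran]-4-ol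
Product: 13 (1R,3R,4R,4aS,8aS)-4-ethenyl-3,4a,8,8-tetramethyldecahydronaphthalene-1,4-diol
Conditions: Me3SI (5 equiv), n-BuLi (4.8 equiv), THF, −10 °C to rt
Reagents that add atoms: trimethylsulfonium iodide, C[S+](C)C.[I-]
Why: Dimethylsulfonium methylide opens the epoxide at its unsubstituted CH2 and the resulting β-alkoxy sulfonium salt eliminates Me2S through its ylide (one-carbon homologation of an epoxide to an allylic alcohol), which leaves the C9–O bond and therefore the 9α-OH configuration untouched.

Step 9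
Reactants: 13 (1R,3R,4R,4aS,8aS)-4-ethenyl-3,4a,8,8-tetramethyldecahydronaphthalene-1,4-diol
Product: 14 (1R,3R,4R,4aS,8aS)-4-ethenyl-4-hydroxy-3,4a,8,8-tetramethyldecahydronaphthalen-1-yl acetate
Conditions: Ac2O (3 equiv), DMAP (0.2 equiv), pyridine, 45 °C
Reagents that add atoms: acetic anhydride, CC(=O)OC(C)=O
Why: DMAP-catalysed acetylation acylates the secondary 6β-hydroxyl while the tertiary, doubly flanked 9-hydroxyl does not react, so no protecting group is needed.

Step 10
Reactants: 15 pyrrolidine-2,4-dione (tetramic acid)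
Product: 16 4-bromo-1,5-dihydro-2H-pyrrol-2-one
Conditions: (COBr)2 (1.2 equiv), DMF (cat.), CH2Cl2, 0 °C to rt
Reagents that add atoms: oxalyl bromide, BrC(=O)C(=O)Br
Why: Vilsmeier-type deoxybromination of the enolised 4-carbonyl (vinylogous acid to vinylogous acyl bromide), as used routinely for tetronic acids, gives the 4-bromo unsaturated lactam.

Step 11
Reactants: 14 (1R,3R,4R,4aS,8aS)-4-ethenyl-4-hydroxy-3,4a,8,8-tetramethyldecahydronaphthalen-1-yl acetate; 16 4-bromo-1,5-dihydro-2H-pyrrol-2-one
Product: 18 (1R,3R,4R,4aS,8aS)-4-hydroxy-3,4a,8,8-tetramethyl-4-[2-(5-oxo-2,5-dihydro-1H-pyrrol-3-yl)ethyl]decahydronaphthalen-1-yl acetate, via B-alkyl-9-BBN adduct 17 (not isolated)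
Conditions: 9-BBN (2.5 equiv), THF, 0 °C to rt; then 16, PdCl2(dppf) (5 mol %), AsPh3 (10 mol %), Cs2CO3 (3 equiv), DMF/H2O, 50 °C
Reagents that add atoms: none
Why: Anti-Markovnikov hydroboration of the monosubstituted alkene followed by B-alkyl Suzuki–Miyaura coupling with the vinylogous acyl bromide forms C12–C13 and completes the side chain without touching a stereocentre, and the hindered acetate, the tertiary alcohol and the lactam N–H tolerate the mild carbonate conditions.

## Compound list

1 | 4-methylphenol (para-cresol) | Cc1ccc(O)cc1 | starting material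
2 | 4-methoxy-4-methylcyclohexa-2,5-dien-1-one | COC1(C)C=CC(=O)C=C1 | intermediate
3 | (4R,5R)-4-methoxy-4,5-dimethylcyclohex-2-en-1-one | O=C1C=C[C@@](OC)(C)[C@H](C)C1 | intermediate
4 | 5-bromo-2-methylpent-2-ene | CC(C)=CCCBr | starting material
5 | (4-methylpent-3-en-1-yl)magnesium bromide | CC(C)=CCC[Mg]Br | intermediate
6 | {[(4R,5R)-4-methoxy-4,5-dimethyl-3-(4-methylpent-3-en-1-yl)cyclohex-1-en-1-yl]oxy}trimethylsilane (C3 epimers) | C[Si](C)(C)OC1=CC(CCC=C(C)C)[C@@](OC)(C)[C@H](C)C1 | intermediate
7 | (4R,5R)-4-methoxy-4,5-dimethyl-3-(4-methylpent-3-en-1-yl)cyclohex-2-en-1-one | O=C1C=C(CCC=C(C)C)[C@@](OC)(C)[C@H](C)C1 | intermediate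
8 | (2S,6R)-2,6-dimethyl-2-(4-methylpent-3-en-1-yl)cyclohexane-1,4-dione | O=C1C[C@@H](C)C(=O)[C@@](C)(CCC=C(C)C)C1 | intermediate
9 | (3R,4aS,8aS)-3,4a,8,8-tetramethyloctahydronaphthalene-1,4-dione | O=C1C[C@@H](C)C(=O)[C@@]2(C)CCCC(C)(C)[C@H]12 | intermediate
10 | (2R,4R,4aS,8aS)-4-hydroxy-2,5,5,8a-tetramethyloctahydronaphthalen-1(2H)-one | O[C@@H]1C[C@@H](C)C(=O)[C@@]2(C)CCCC(C)(C)[C@H]12 | intermediate
11 | (1R,3R,4aS,8aS)-3,4a,8,8-tetramethyl-4-methylidenedecahydronaphthalen-1-ol | O[C@@H]1C[C@@H](C)C(=C)[C@@]2(C)CCCC(C)(C)[C@H]12 | intermediate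
12 | (1R,2R,4R,4aS,8aS)-2,5,5,8a-tetramethyloctahydro-2H-spiro[naphthalene-1,2'-oxiran]-4-ol | O[C@@H]1C[C@@H](C)[C@]3(CO3)[C@@]2(C)CCCC(C)(C)[C@H]12 | intermediate
13 | (1R,3R,4R,4aS,8aS)-4-ethenyl-3,4a,8,8-tetramethyldecahydronaphthalene-1,4-diol | O[C@@H]1C[C@@H](C)[C@](O)(C=C)[C@@]2(C)CCCC(C)(C)[C@H]12 | intermediate
14 | (1R,3R,4R,4aS,8aS)-4-ethenyl-4-hydroxy-3,4a,8,8-tetramethyldecahydronaphthalen-1-yl acetate | CC(=O)O[C@@H]1C[C@@H](C)[C@](O)(C=C)[C@@]2(C)CCCC(C)(C)[C@H]12 | intermediate
15 | pyrrolidine-2,4-dione | O=C1CC(=O)CN1 | starting material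
16 | 4-bromo-1,5-dihydro-2H-pyrrol-2-one | O=C1C=C(Br)CN1 | intermediate
17 | (1R,3R,4R,4aS,8aS)-4-[2-(9-borabicyclo[3.3.1]nonan-9-yl)ethyl]-4-hydroxy-3,4a,8,8-tetramethyldecahydronaphthalen-1-yl acetate | CC(=O)O[C@@H]1C[C@@H](C)[C@](O)(CCB3C4CCCC3CCC4)[C@@]2(C)CCCC(C)(C)[C@H]12 | intermediate
18 | (1R,3R,4R,4aS,8aS)-4-hydroxy-3,4a,8,8-tetramethyl-4-[2-(5-oxo-2,5-dihydro-1H-pyrrol-3-yl)ethyl]decahydronaphthalen-1-yl acetate | CC(=O)O[C@@H]1C[C@@H](C)[C@](O)(CCC2=CC(=O)NC2)[C@@]2(C)CCCC(C)(C)[C@H]12 | target

## Step count and risks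

Total step count: 11. Longest linear sequence: 10 (steps 1–9 and 11; step 10 is the convergent branch).

Steps most likely to fail: step 4, step 6 and step 8.

**Step 4 (the proposed new cascade).** If the one-pot reaction is diverted, for example by Prins closure of the alkene onto a carbonyl or oxocarbenium ion, the two events are run separately with established reactions, starting from 7. CF3CO2H in wet CH2Cl2 at 0 °C performs only the acid-catalysed quinol-type 1,2-methyl shift with loss of methanol, and the monocyclic dione 8 is isolated. HCl gas in CH2Cl2 at −30 °C then adds to the trisubstituted alkene (Markovnikov) to give the tertiary chloride (2S,6R)-2-(4-chloro-4-methylpentyl)-2,6-dimethylcyclohexane-1,4-dione F1. TiCl4 in CH2Cl2 at −40 °C effects the Lewis-acid α-tert-alkylation of the ketone through its enol (Reetz-type; only the C5 enol can close a six-membered ring), and NaOMe/MeOH equilibration returns to 9.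

**Step 6 (methylenation of a ketone flanked by a quaternary and a tertiary carbon).** If the Wittig reaction stalls, the methylene is introduced by Peterson olefination, starting from 10. The small, non-basic organocerium reagent from Me3SiCH2Li and CeCl3 (THF, −78 °C) adds to the C9 carbonyl from the α face to give (1R,3R,4S,4aS,8aS)-3,4a,8,8-tetramethyl-4-[(trimethylsilyl)methyl]decahydronaphthalene-1,4-diol F2. KH in THF then eliminates silanolate and the route is rejoined at 11.

**Step 8 (SN2 opening at a CH2 next to a fully substituted, crowded carbon).** If the ylide homologation fails, the epoxide is bypassed, starting from 11. OsO4 (cat.)/NMO dihydroxylates the exocyclic alkene from the α face to give (1R,3R,4R,4aS,8aS)-4-(hydroxymethyl)-3,4a,8,8-tetramethyldecahydronaphthalene-1,4-diol F3. TEMPO (cat.)/PhI(OAc)2 oxidises only the primary alcohol to (1R,2R,4R,4aS,8aS)-1,4-dihydroxy-2,5,5,8a-tetramethyldecahydronaphthalene-1-carbaldehyde F4. Wittig methylenation with Ph3P=CH2 (THF, −78 to 0 °C) then gives 13, where the route is rejoined.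

## Further compounds

F1 | step 4 | (2S,6R)-2-(4-chloro-4-methylpentyl)-2,6-dimethylcyclohexane-1,4-dione | O=C1C[C@@H](C)C(=O)[C@@](C)(CCCC(C)(C)Cl)C1
F2 | step 6 | (1R,3R,4S,4aS,8aS)-3,4a,8,8-tetramethyl-4-[(trimethylsilyl)methyl]decahydronaphthalene-1,4-diol | O[C@@H]1C[C@@H](C)[C@@](O)(C[Si](C)(C)C)[C@@]2(C)CCCC(C)(C)[C@H]12
F3 | step 8 | (1R,3R,4R,4aS,8aS)-4-(hydroxymethyl)-3,4a,8,8-tetramethyldecahydronaphthalene-1,4-diol | O[C@@H]1C[C@@H](C)[C@](O)(CO)[C@@]2(C)CCCC(C)(C)[C@H]12
F4 | step 8 | (1R,2R,4R,4aS,8aS)-1,4-dihydroxy-2,5,5,8a-tetramethyldecahydronaphthalene-1-carbaldehyde | O[C@@H]1C[C@@H](C)[C@](O)(C=O)[C@@]2(C)CCCC(C)(C)[C@H]12
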